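**Retrosynthetic overview**
- The strategy rests on the benzene ring of the target: C2 and C4 carry hydroxyls in a 1,3 relationship, C1 carries the carboxyl, and C6 carries the CH2 of the (2S,12S)-2,12-diacetoxytridecyl chain. C2–C5 with both oxygens map onto the bis(silyl enol ether) of cyclohexane-1,3-dione; C1 and C6 map onto C2 and C3 of a 2-ynoate.
- The benzene ring is the only ring and is made late: a Diels–Alder/retro-Diels–Alder (Alder–Rickert) sequence between the diene and allyl (5S,15S)-5,15-diacetoxyhexadec-2-ynoate forms C1–C2 and C5–C6 and expels ethylene.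
- The ynoate comes from BF3-mediated opening of an (S,S)-epoxy acetate by lithiated allyl propiolate (C3–C4 bond), followed by acetylation.
- The epoxide comes from (S)-tridec-12-en-2-yl acetate by epoxidation and hydrolytic kinetic resolution; the alkenol comes from (S)-propylene oxide and a decenyl Grignard reagent.
- Last step: removal of the allyl ester with Pd(PPh3)4 and morpholine.

Key step: step 9

Remark: for alkyl oxiranes the (S,S)-(salen)Co(OAc) catalyst is assumed to hydrate the (R)-epoxide and leave the (S)-epoxide; if the sense proved opposite, the (R,R) catalyst would be used and nothing else changes.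

**Route**

Step 1
Reactants: 1 10-bromodec-1-ene; 2 (S)-propylene oxide
Product: 4 (S)-tridec-12-en-2-ol, via dec-9-en-1-ylmagnesium bromide 3 (not isolated)
Conditions: Mg, THF, rt → 40 °C; then CuI (10 mol%), 2, −30 → 0 °C; aq. NH4Cl
Reagents that add atoms: none
Why: Copper-catalysed Grignard opening of a terminal epoxide occurs by SN2 attack at the CH2 carbon, so the (S)-carbinol centre of the chiral-pool epoxide is carried over unchanged.

Step 2
Reactants: 4 (S)-tridec-12-en-2-ol
Product: 5 (S)-tridec-12-en-2-yl acetate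
Conditions: Ac2O, pyridine, DMAP (cat.), CH2Cl2, 0 °C → rt
Reagents that add atoms: acetic anhydride, CC(=O)OC(C)=O
Why: Nucleophile-catalysed O-acylation of a secondary alcohol installs the acetate that the target keeps and masks the hydroxyl for the later organolithium step.

Step 3
Reactants: 5 (S)-tridec-12-en-2-yl acetate
Product: 6 (2S)-11-(oxiran-2-yl)undecan-2-yl acetate (both epimers at the oxirane carbon)
Conditions: mCPBA, NaHCO3, CH2Cl2, 0 °C → rt
Reagents that add atoms: 3-chloroperoxybenzoic acid, OOC(=O)c1cccc(Cl)c1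
Why: Prilezhaev epoxidation of the terminal alkene should give the oxirane as a near-equal mixture of epimers, since the remote C2 centre exerts no control.

Step 4
Reactants: 6 (2S)-11-(oxiran-2-yl)undecan-2-yl acetate (epimer mixture)
Product: 7 (2S)-11-[(2S)-oxiran-2-yl]undecan-2-yl acetate
Conditions: (S,S)-(salen)Co(OAc) (0.5 mol%; salen = N,N′-bis(3,5-di-tert-butylsalicylidene)cyclohexane-1,2-diamine dianion, trivalent cobalt), H2O (0.55 equiv), THF, 0 °C → rt; chromatography
Reagents that add atoms: none
Why: In the Jacobsen hydrolytic kinetic resolution the chiral cobalt catalyst should hydrate the (R)-oxirane epimer much faster than the (S)-epimer, so the recovered epoxide is the (S,S) diastereomer, set by catalyst control and easily separated from the polar diol.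

Step 5
Reactants: 8 propiolic acid; 9 allyl alcohol
Product: 10 allyl propiolate
Conditions: DCC, DMAP (cat.), CH2Cl2, −20 → 0 °C; filtration, distillation
Reagents that add atoms: none
Why: Steglich esterification at low temperature converts the acid into the allyl ester while keeping conjugate addition to the ynoate slow.

Step 6
Reactants: 10 allyl propiolate; 7 (2S)-11-[(2S)-oxiran-2-yl]undecan-2-yl acetate
Product: 12 allyl (5S,15S)-15-acetoxy-5-hydroxyhexadec-2-ynoate, via allyl 3-lithiopropiolate 11 (not isolated)
Conditions: 10 (3 equiv), n-BuLi (2.9 equiv), THF, −90 → −78 °C; BF3·OEt2 (3 equiv); then 7, −78 °C; aq. NH4Cl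
Reagents that add atoms: none
Why: In this Yamaguchi–Hirao alkynylation the BF3-activated epoxide is opened by SN2 attack of the lithium acetylide at its CH2 carbon, so the (S)-oxirane carbon becomes C5 (S) untouched, and the stabilised acetylide should be too weak a nucleophile at −78 °C to attack the acetate.

Step 7
Reactants: 12 allyl (5S,15S)-15-acetoxy-5-hydroxyhexadec-2-ynoate
Product: 13 allyl (5S,15S)-5,15-diacetoxyhexadec-2-ynoate
Conditions: Ac2O (1.5 equiv), Sc(OTf)3 (1 mol%), MeCN, −20 → 0 °C
Reagents that add atoms: acetic anhydride, CC(=O)OC(C)=O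
Why: Lewis-acid-catalysed acetylation of the secondary alcohol avoids base, which could isomerise the ynoate to an allenoate or eliminate the homopropargylic acetate.

Step 8
Reactants: 14 cyclohexane-1,3-dione
Product: 16 1,3-bis(trimethylsilyloxy)cyclohexa-1,3-diene, via 3-(trimethylsilyloxy)cyclohex-2-en-1-one 15 (not isolated)
Conditions: TMSOTf (2.2 equiv), Et3N (2.6 equiv), Et2O, 0 °C → rt; removal of the ammonium triflate layer, bulb-to-bulb distillation
Reagents that add atoms: trimethylsilyl trifluoromethanesulfonate, C[Si](C)(C)OS(=O)(=O)C(F)(F)F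
Why: Two successive soft enolisation/O-silylation events give the diene, and because the dione is symmetric either deprotonation of the intermediate silyloxy enone leads to the same 1,3-bis(silyloxy)-1,3-diene.

Step 9
Reactants: 13 allyl (5S,15S)-5,15-diacetoxyhexadec-2-ynoate; 16 1,3-bis(trimethylsilyloxy)cyclohexa-1,3-diene
Product: 19 allyl 2-[(2S,12S)-2,12-diacetoxytridecyl]-4,6-dihydroxybenzoate, via bicyclo[2.2.2]octa-2,5-diene cycloadduct 17 (not isolated), via aryl bis(trimethylsilyl) ether 18 (not isolated)
Conditions: 16 (4 equiv), neat (or minimal mesitylene), sealed tube, Ar, 150–160 °C; then THF/1 M aq. HCl, 0 °C → rt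
Reagents that add atoms: none
Why: The electron-rich diene (HOMO) and the electron-poor ynoate (LUMO) undergo a concerted, polarised [4+2] cycloaddition to a bicyclo[2.2.2]octa-2,5-diene, which at the same temperature undergoes retro-[4+2] loss of its ethano bridge as ethylene, the gain of aromaticity driving the sequence. The closest known reaction type is the Alder–Rickert synthesis of 2,4-dioxygenated benzoates from 1,3-bis(silyloxy)cyclohexa-1,3-dienes and acetylenic esters. The benzene ring is closed intermolecularly by this cycloaddition, four ring carbons coming from the diene and two from the alkyne, with C1–C2 and C5–C6 formed in the same step. No lasting stereocentre is created, since the bridgehead centres of the adduct disappear on aromatisation and the two side-chain centres, already acetylated, lie away from the reacting π system. The step needs regioselectivity, which the matched polarisation should secure: the unsubstituted diene terminus, made most nucleophilic by both silyloxy groups, bonds to the chain-bearing β-carbon of the ynoate and the oxygenated terminus bonds to the ester-bearing α-carbon. The unactivated allyl alkene should not compete as a dienophile, and brief dilute acid removes both aryl silyl ethers without touching the acetates.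

Step 10
Reactants: 19 allyl 2-[(2S,12S)-2,12-diacetoxytridecyl]-4,6-dihydroxybenzoate
Product: 20 2-[(2S,12S)-2,12-diacetoxytridecyl]-4,6-dihydroxybenzoic acid (CNP0203944.2)
Conditions: Pd(PPh3)4 (5 mol%), morpholine (3 equiv), THF, 0 °C → rt; wash at pH 3 (aq. NaH2PO4/citric acid)
Reagents that add atoms: none
Why: In this Tsuji–Trost deallylation the zerovalent palladium complex ionises the allyl ester to a π-allyl complex and the carboxylate, and morpholine traps the allyl group under conditions that should leave the secondary acetates and the phenols untouched.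

**Compound list**
1 | 10-bromodec-1-ene | BrCCCCCCCCC=C | starting material
2 | (S)-propylene oxide | C[C@H]1CO1 | starting material
3 | dec-9-en-1-ylmagnesium bromide | C=CCCCCCCCC[Mg]Br | intermediate
4 | (S)-tridec-12-en-2-ol | C[C@H](O)CCCCCCCCCC=C | intermediate
5 | (S)-tridec-12-en-2-yl acetate | CC(=O)O[C@@H](C)CCCCCCCCCC=C | intermediate
6 | (2S)-11-(oxiran-2-yl)undecan-2-yl acetate (both oxirane epimers) | CC(=O)O[C@@H](C)CCCCCCCCCC1CO1 | intermediate
7 | (2S)-11-[(2S)-oxiran-2-yl]undecan-2-yl acetate | CC(=O)O[C@@H](C)CCCCCCCCC[C@H]1CO1 | intermediate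
8 | propiolic acid | C#CC(=O)O | starting material
9 | allyl alcohol | C=CCO | starting material
10 | allyl propiolate | C#CC(=O)OCC=C | intermediate
11 | allyl 3-lithiopropiolate | [Li]C#CC(=O)OCC=C | intermediate
12 | allyl (5S,15S)-15-acetoxy-5-hydroxyhexadec-2-ynoate | O[C@@H](CCCCCCCCC[C@H](C)OC(C)=O)CC#CC(=O)OCC=C | intermediate
13 | allyl (5S,15S)-5,15-diacetoxyhexadec-2-ynoate | CC(=O)O[C@@H](CCCCCCCCC[C@H](C)OC(C)=O)CC#CC(=O)OCC=C | intermediate
14 | cyclohexane-1,3-dione | O=C1CCCC(=O)C1 | starting material
15 | 3-(trimethylsilyloxy)cyclohex-2-en-1-one | C[Si](C)(C)OC1=CC(=O)CCC1 | intermediate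
16 | 1,3-bis(trimethylsilyloxy)cyclohexa-1,3-diene | C[Si](C)(C)OC1=CC(O[Si](C)(C)C)=CCC1 | intermediate
17 | allyl 3-[(2S,12S)-2,12-diacetoxytridecyl]-1,5-bis(trimethylsilyloxy)bicyclo[2.2.2]octa-2,5-diene-2-carboxylate (bridgehead configuration undefined) | CC(=O)O[C@@H](CCCCCCCCC[C@H](C)OC(C)=O)CC1=C(C(=O)OCC=C)C2(O[Si](C)(C)C)CCC1C(O[Si](C)(C)C)=C2 | intermediate
18 | allyl 2-[(2S,12S)-2,12-diacetoxytridecyl]-4,6-bis(trimethylsilyloxy)benzoate | CC(=O)O[C@@H](CCCCCCCCC[C@H](C)OC(C)=O)Cc1cc(O[Si](C)(C)C)cc(O[Si](C)(C)C)c1C(=O)OCC=C | intermediate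
19 | allyl 2-[(2S,12S)-2,12-diacetoxytridecyl]-4,6-dihydroxybenzoate | CC(=O)O[C@@H](CCCCCCCCC[C@H](C)OC(C)=O)Cc1cc(O)cc(O)c1C(=O)OCC=C | intermediate
20 | 2-[(2S,12S)-2,12-diacetoxytridecyl]-4,6-dihydroxybenzoic acid | CC(=O)O[C@@H](CCCCCCCCC[C@H](C)OC(C)=O)Cc1cc(O)cc(O)c1C(=O)O | target

**Step count**
Total: 10 steps. Longest linear sequence: 8 steps (steps 1, 2, 3, 4, 6, 7, 9, 10); steps 5 and 8 make the two side reagents.

**Steps most likely to fail**

1. Step 9 (key step). The cycloaddition of the β-alkyl ynoate may be too slow at temperatures the bis(silyloxy)diene tolerates, so that desilylation, aromatisation or oligomerisation of the diene outruns adduct formation. Fallback: attach the side chain to a preformed resorcinol ring and add the carboxyl afterwards, setting out from epoxide 7 and returning at the target 20. The Grignard reagent [3,5-bis(benzyloxy)phenyl]magnesium bromide F1 would be made from commercial 1,3-bis(benzyloxy)-5-bromobenzene and Mg in THF. With CuI (10 mol%) at −30 °C, where epoxide opening should outpace addition to the acetate, it should open 7 at the CH2 carbon to give (2S,12S)-13-[3,5-bis(benzyloxy)phenyl]-12-hydroxytridecan-2-yl acetate F2 with the carbinol configuration retained. Acetylation (Ac2O, pyridine, DMAP) would give (2S,12S)-13-[3,5-bis(benzyloxy)phenyl]tridecane-2,12-diyl diacetate F3. Vilsmeier–Haack formylation (POCl3, DMF) should go to the ring carbon ortho to the chain and para to a benzyloxy group, the position between the two ethers being more hindered, giving (2S,12S)-13-[3,5-bis(benzyloxy)-2-formylphenyl]tridecane-2,12-diyl diacetate F4. Pinnick oxidation (NaClO2, NaH2PO4, 2-methylbut-2-ene, t-BuOH/H2O) would give 2,4-bis(benzyloxy)-6-[(2S,12S)-2,12-diacetoxytridecyl]benzoic acid F5, and hydrogenolysis (H2, Pd/C, EtOAc) would give 20.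

2. Step 6. Self-condensation or oligomerisation of the lithiated propiolate, or its attack on the side-chain acetate, may compete with epoxide opening. Fallback: introduce the alkyne and the ester carbon separately, setting out from epoxide 7 and returning at ynoate 13. Commercial lithium (trimethylsilyl)acetylide with BF3·OEt2 in THF at −78 °C should open 7 to (2S,12S)-12-hydroxy-15-(trimethylsilyl)pentadec-14-yn-2-yl acetate F6. Acetylation (Ac2O, pyridine, DMAP) would give (2S,12S)-15-(trimethylsilyl)pentadec-14-yne-2,12-diyl diacetate F7, and buffered desilylation (TBAF, AcOH, THF, 0 °C) would give (2S,12S)-pentadec-14-yne-2,12-diyl diacetate F8. Copper-catalysed carboxylative coupling of the terminal alkyne with CO2 and allyl chloride ((IPr)CuCl cat., IPr = 1,3-bis(2,6-diisopropylphenyl)imidazol-2-ylidene, K2CO3, DMF, 60 °C) would then give 13.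

3. Step 10. Aminolysis of an acetate by the amine scavenger, allyl transfer to the free phenols, or lactonisation/decarboxylation of the sensitive hydroxy acid during work-up may erode the final product. Fallback: carry the carboxyl as a benzyl ester and release it by neutral hydrogenolysis, setting out from epoxide 7 and returning at the target 20. Commercial benzyl propiolate would be lithiated (n-BuLi, THF, −78 °C) to benzyl 3-lithiopropiolate F9, which with BF3·OEt2 should open 7 to benzyl (5S,15S)-15-acetoxy-5-hydroxyhexadec-2-ynoate F10. Acetylation (Ac2O, Sc(OTf)3 cat., MeCN) would give benzyl (5S,15S)-5,15-diacetoxyhexadec-2-ynoate F11. Heating with diene 16 as in step 9 should give the benzyl bicyclo[2.2.2]octadiene cycloadduct F12, then the benzyl bis(trimethylsilyl) ether F13 and, after dilute acid, benzyl 2-[(2S,12S)-2,12-diacetoxytridecyl]-4,6-dihydroxybenzoate F14. Hydrogenolysis (H2, Pd/C, EtOAc, rt) would then give 20 with no amine or base present.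

Further compounds
F1 | step 9 | [3,5-bis(benzyloxy)phenyl]magnesium bromide | Br[Mg]c1cc(OCc2ccccc2)cc(OCc2ccccc2)c1
F2 | step 9 | (2S,12S)-13-[3,5-bis(benzyloxy)phenyl]-12-hydroxytridecan-2-yl acetate | CC(=O)O[C@@H](C)CCCCCCCCC[C@H](O)Cc1cc(OCc2ccccc2)cc(OCc2ccccc2)c1
F3 | step 9 | (2S,12S)-13-[3,5-bis(benzyloxy)phenyl]tridecane-2,12-diyl diacetate | CC(=O)O[C@@H](C)CCCCCCCCC[C@H](OC(C)=O)Cc1cc(OCc2ccccc2)cc(OCc2ccccc2)c1
F4 | step 9 | (2S,12S)-13-[3,5-bis(benzyloxy)-2-formylphenyl]tridecane-2,12-diyl diacetate | CC(=O)O[C@@H](C)CCCCCCCCC[C@H](OC(C)=O)Cc1cc(OCc2ccccc2)cc(OCc2ccccc2)c1C=O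
F5 | step 9 | 2,4-bis(benzyloxy)-6-[(2S,12S)-2,12-diacetoxytridecyl]benzoic acid | CC(=O)O[C@@H](C)CCCCCCCCC[C@H](OC(C)=O)Cc1cc(OCc2ccccc2)cc(OCc2ccccc2)c1C(=O)O
F6 | step 6 | (2S,12S)-12-hydroxy-15-(trimethylsilyl)pentadec-14-yn-2-yl acetate | CC(=O)O[C@@H](C)CCCCCCCCC[C@H](O)CC#C[Si](C)(C)C
F7 | step 6 | (2S,12S)-15-(trimethylsilyl)pentadec-14-yne-2,12-diyl diacetate | CC(=O)O[C@@H](C)CCCCCCCCC[C@H](OC(C)=O)CC#C[Si](C)(C)C
F8 | step 6 | (2S,12S)-pentadec-14-yne-2,12-diyl diacetate | CC(=O)O[C@@H](C)CCCCCCCCC[C@H](OC(C)=O)CC#C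
F9 | step 10 | benzyl 3-lithiopropiolate | [Li]C#CC(=O)OCc1ccccc1
F10 | step 10 | benzyl (5S,15S)-15-acetoxy-5-hydroxyhexadec-2-ynoate | O[C@@H](CCCCCCCCC[C@H](C)OC(C)=O)CC#CC(=O)OCc1ccccc1
F11 | step 10 | benzyl (5S,15S)-5,15-diacetoxyhexadec-2-ynoate | CC(=O)O[C@@H](CCCCCCCCC[C@H](C)OC(C)=O)CC#CC(=O)OCc1ccccc1
F12 | step 10 | benzyl 3-[(2S,12S)-2,12-diacetoxytridecyl]-1,5-bis(trimethylsilyloxy)bicyclo[2.2.2]octa-2,5-diene-2-carboxylate | CC(=O)O[C@@H](CCCCCCCCC[C@H](C)OC(C)=O)CC1=C(C(=O)OCc3ccccc3)C2(O[Si](C)(C)C)CCC1C(O[Si](C)(C)C)=C2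
F13 | step 10 | benzyl 2-[(2S,12S)-2,12-diacetoxytridecyl]-4,6-bis(trimethylsilyloxy)benzoate | CC(=O)O[C@@H](CCCCCCCCC[C@H](C)OC(C)=O)Cc1cc(O[Si](C)(C)C)cc(O[Si](C)(C)C)c1C(=O)OCc1ccccc1
F14 | step 10 | benzyl 2-[(2S,12S)-2,12-diacetoxytridecyl]-4,6-dihydroxybenzoate | CC(=O)O[C@@H](CCCCCCCCC[C@H](C)OC(C)=O)Cc1cc(O)cc(O)c1C(=O)OCc1ccccc1
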